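**Remark on conventions and one assumption.** Atoms carry germacranolide numbers throughout, also in open-chain intermediates: ring carbons C1–C10, C11 (lactone α-carbon on C7), C12 (lactone carbonyl, closed onto the oxygen of C6), C13 (CH2 on C11), C14 (methyl on C10), C15 (methyl on C4). TBS = tert-butyldimethylsilyl, TES = triethylsilyl, TIPS = triisopropylsilyl, PMB = 4-methoxybenzyl, Ms = methanesulfonyl, Ipc = isopinocampheyl. It is assumed that (R)-(−)-linalool is used at commercial enantiomeric purity and that the small amount of diastereomer this causes is removed after the crotylation.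

## Analysis of the target

Target 33 is a germacranolide: a ten-membered carbocycle (C1–C10) fused through C6–C7 to a butenolide whose tetrasubstituted alkene C7=C11 carries the acetoxymethyl carbon C13. The ring bears a trisubstituted epoxide at C4–C5 in which C3 and C6 lie on the same side (a cis epoxide, methyl C15 on C4), a methacrylate on C8, a free secondary hydroxyl on C1 and the methyl C14 on C10. There are six stereocentres, 1S, 4R, 5S, 6S, 8S and 10R. C4–C5–C6 are contiguous, C8 is insulated from C6 by the sp2 carbon C7, and C10/C1 form an anti methyl/hydroxyl pair. The hydrogen on C6 is γ to the lactone carbonyl and β to the epoxide oxygen, so base can epimerise C6 or open the epoxide by elimination. The allylic acetate, the methacrylate (a Michael acceptor) and the epoxide (acid, transannular attack by the C1 hydroxyl) add further limits. The difficulty is the medium ring combined with stereocentres that cannot all relay to each other, and three oxygens (C1, C8, C13) that must end in three different states. The strategy rests on one feature: C6 is the γ-carbon of the butenolide and therefore nucleophilic once the lactone is written as a 2-silyloxyfuran, C5 carries oxygen, and the neighbouring C4 oxygen can chelate. C5–C6 is thus a vinylogous aldol bond that can also close the ring.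

## Retrosynthetic reasoning

**Ester and silyl adjustments (33 back to 29).** The acetate on C13 and the methacrylate on C8 are cut first, because neither survives the base needed to make the epoxide. Target 33 comes from diol 32 by acylation of the primary hydroxyl only, 32 from bis-silyl ether 31, 31 from alcohol 30, and 30 from the fully silylated epoxide 29. The forward steps must distinguish a secondary TES ether from two TBS ethers, and a primary from a hindered secondary alcohol.

**The C5–O bond of the epoxide (29 back to 26).** The epoxide oxygen is kept on C4 and the bond to C5 is cut, giving hydroxy mesylate 28, its PMB ether 27 and the C5 alcohol 26. Cutting here and not at C4–O keeps the quaternary centre untouched. The closure inverts C5, so 26 must carry the opposite (5R) configuration.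

**The C5–C6 bond, which also opens the ten-membered ring (26 back to 25).** In 26 a hydroxyl on C5 sits next to the γ-carbon of a butenolide, the retron of a vinylogous aldol addition. Cutting C5–C6 removes the ring and two stereocentres in one stroke and leaves silyloxyfuran aldehyde 25. No other ring bond has this polarity match, and no other cut leaves an aldehyde flanked by a chelating ether. The forward reaction has to close a ten-membered ring against oligomerisation, attack through C6 and not C11, and set 5R and 6S.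

**Unmasking the two reacting ends (25 back to 22).** The silyl dienol ether of 25 is the enol form of butenolide 24, and the aldehyde of 24 is the cleaved vinyl group of 22. The vinyl group is carried from the start because it is inert to everything before, and the aldehyde it gives cannot enolise.

**The C7–C8 bond (22 back to 13 and 18).** Cutting between the butenolide β-carbon and the carbinol C8 divides the molecule into a chain aldehyde 13 and iodobutenolide 18 of comparable size. Since a β-branched aldehyde gives no useful 1,3-induction, C8 is set afterwards: the coupling product 19 is oxidised to ketone 20 and reduced under catalyst control to 21, then silylated to 22.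

**The C11–C13 bond of the lactone fragment (18 back to 14).** The nucleophilic carbon of tetronic acid 14 corresponds to C11 and its enol carbon to C7. One formylation with halogen exchange of the enol gives 15, halide exchange gives 16, reduction 17 and silylation 18.

**The C1–C10 bond (13 back to 4 and 5).** Aldehyde 13 comes from alcohol 12 and this from diene 10 by anti-Markovnikov hydration of the less hindered vinyl group. The anti C14-methyl/C1-hydroxyl pair of 9 is the retron of an E-crotyl addition to aldehyde 4, so trans-but-2-ene 5 is the four-carbon source. The cis isomer would give the syn pair. This cut sets two stereocentres by reagent control and brings C8–C10 and C14 in one step.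

**Back to the chiral pool (4 back to 1).** Aldehyde 4 is the cleavage product of the trisubstituted alkene of PMB ether 2 (through epoxide 3), and 2 is the ether of (R)-linalool 1. Linalool supplies C1–C5 and C15 and the quaternary C4 with the correct configuration.

## Alternatives that were turned down

**Alternative 1: photocycloaddition, then cycloreversion.**
- Disconnection: the ring is traced to a tricyclic photoadduct, A1, the cis-anti-cis tricyclo[4.4.0.0(2,5)]decanone ester that holds all ten ring carbons.
- Forward key step: an enone and a cyclobutene partner are irradiated to form C4–C5 and C1–C10. Thermal opening of the central cyclobutane in the other sense then releases a cyclodeca-1,5-dienone.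
- For it: the ten-membered ring appears without high dilution and without an entropic penalty, and the reaction type is well established for germacrane skeletons. On ring formation it is safer than the chosen route.
- Against it: the target has no ring alkene left apart from C7=C11. After the ring is made from A1, both ring alkenes must be converted on a flexible ring, by facial and regioselective hydration at C1/C10 and by epoxidation of an enone at C4/C5. C15 arrives as an ester that must be reduced to methyl. The butenolide with C13 has to be grafted onto C6/C7. The thermolysis also runs through a 1,5-diene that can undergo Cope rearrangement.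
- Comparison: five of six stereocentres would rest on substrate control in a medium ring, and the step count after A1 is high. The chosen route sets four centres by reagent or pool control before the ring exists.

**Alternative 2: anionic oxy-Cope ring expansion.**
- Disconnection: C8–C9 is formed and C1–C6 broken in a [3,3] shift that opens a six-membered ring to dienone A2, (8S)-8-(4-methoxybenzyloxy)germacra-1(10)E,4Z-dien-6-one.
- Forward key step: the potassium alkoxide of a 1,2-dialkenyl cyclohexanol from the terpene pool rearranges on warming.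
- For it: the ring expansion is reliable, needs no dilution, delivers the 4Z alkene that a cis epoxide requires, and carries C8 oxygen with the right configuration. On the ring-forming event it is stronger than the chosen route.
- Against it: A2 still lacks the lactone and three stereocentres. Annulating the butenolide needs enolate chemistry at C7, which lies between the C6 ketone and the C8 ether, so β-elimination of the C8 oxygen threatens. The 1(10) alkene must be hydrated with control of both C1 and C10. The conjugated 4Z alkene must be epoxidised and C6 reduced with defined faces.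
- Comparison: the ring is easier, the functionalisation afterwards is much harder. The chosen route offers the reverse balance: after ring closure only protecting-group and ester operations and one epoxide closure remain.

**Alternative 3: Nozaki–Hiyama–Kishi macrocyclisation at C6–C7.**
- Disconnection: C6–C7 and the lactone C–O bond are cut, leading to a C7 alkenyl iodide with a cis ester and an epoxy aldehyde at C6.
- Forward key step: a chromium-mediated, nickel-catalysed addition closes the ring and the alkoxide lactonises, giving A3, the assembled epoxy butenolide with C8 PMB and C1 TBS ethers.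
- For it: the reaction type is known for medium rings, the lactone forms in the same operation, the epoxide can be installed early by catalyst control so that no inversion step is needed, and A3 is only three steps from the target. On precedent and on length of the endgame it is stronger.
- Against it: it needs a geometrically defined tetrasubstituted β-iodo enoate that already carries the allylic acetate. That acetate is itself a substrate for low-valent nickel and chromium. The epoxy aldehyde is exposed to Lewis-acidic chromium chloride. The electron-poor alkenylchromium is a weak nucleophile. C6 would be set without a chelate to direct it.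
- Comparison: the chosen route uses a far simpler cyclisation precursor (a furan and a non-enolisable aldehyde), makes the bond where the polarity is natural, and controls C5 through a defined chelate. It accepts in exchange that its ring closure is without direct precedent.

Key step: step 18

## Route

Step 1
Reactants: 1 (R)-linalool, (3R)-3,7-dimethylocta-1,6-dien-3-ol
Product: 2 (3R)-3-(4-methoxybenzyloxy)-3,7-dimethylocta-1,6-diene
Conditions: NaH, 4-methoxybenzyl chloride, n-Bu4NI (cat.), DMF/THF, 0 → 50 °C
Reagents that add atoms: 4-methoxybenzyl chloride, COc1ccc(CCl)cc1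
Why: Williamson etherification of the tertiary alkoxide with a reactive benzylic halide under iodide catalysis; the C4–O bond is not touched, so the configuration of 1 is kept.

Step 2
Reactants: 2 (3R)-3-(4-methoxybenzyloxy)-3,7-dimethylocta-1,6-diene
Product: 3 2-[(3R)-3-(4-methoxybenzyloxy)-3-methylpent-4-en-1-yl]-3,3-dimethyloxirane (both epimers at the oxirane CH)
Conditions: mCPBA, NaHCO3, CH2Cl2, 0 °C
Reagents that add atoms: 3-chloroperbenzoic acid, OOC(=O)c1cccc(Cl)c1
Why: Prilezhaev epoxidation; the electron-rich trisubstituted alkene reacts far faster than the vinyl group, which is monosubstituted and deactivated by the allylic ether; the new centre is destroyed in step 3.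

Step 3
Reactants: 3 2-[(3R)-3-(4-methoxybenzyloxy)-3-methylpent-4-en-1-yl]-3,3-dimethyloxirane
Product: 4 (4R)-4-(4-methoxybenzyloxy)-4-methylhex-5-enal
Conditions: H5IO6, THF/Et2O, 0 °C
Reagents that add atoms: none
Why: Periodic acid opens the epoxide to the glycol and cleaves it (Malaprade cleavage) to the C1 aldehyde and acetone; the vinyl group and the aryl ether are inert.

Step 4
Reactants: 4 (4R)-4-(4-methoxybenzyloxy)-4-methylhex-5-enal; 5 trans-but-2-ene
Product: 9 (3R,4S,7R)-7-(4-methoxybenzyloxy)-3,7-dimethylnona-1,8-dien-4-ol, via (E)-but-2-enylpotassium 6 (not isolated), via (E)-but-2-enylbis(isopinocampheyl)borane 7 (not isolated), via bis(isopinocampheyl)borinate 8 (not isolated)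
Conditions: 5, KOt-Bu, n-BuLi, THF, −78 → −45 °C; (+)-Ipc2BOMe [from (−)-α-pinene], −78 °C; BF3·OEt2; 4, −78 °C; NaOH, H2O2, 0 °C → rt
Reagents that add atoms: none
Why: Brown crotylboration through a closed chair (Zimmerman–Traxler) transition state: the E-crotyl unit places the C14 methyl anti to the new hydroxyl, and the isopinocampheyl groups from (−)-α-pinene direct attack to the Re face of the aldehyde, which sets 1S and 10R (3R,4S in 9) by reagent control, the remote C4 centre having no influence.

Step 5
Reactants: 9 (3R,4S,7R)-7-(4-methoxybenzyloxy)-3,7-dimethylnona-1,8-dien-4-ol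
Product: 10 (3R,4S,7R)-4-(tert-butyldimethylsilyloxy)-7-(4-methoxybenzyloxy)-3,7-dimethylnona-1,8-diene
Conditions: TBSOTf, 2,6-lutidine, CH2Cl2, −78 → 0 °C
Reagents that add atoms: tert-butyldimethylsilyl triflate, CC(C)(C)[Si](C)(C)OS(=O)(=O)C(F)(F)F
Why: O-silylation of a hindered secondary alcohol with a silyl triflate and a hindered base; no stereocentre is involved.

Step 6
Reactants: 10 (3R,4S,7R)-4-(tert-butyldimethylsilyloxy)-7-(4-methoxybenzyloxy)-3,7-dimethylnona-1,8-diene
Product: 12 (3R,4S,7R)-4-(tert-butyldimethylsilyloxy)-7-(4-methoxybenzyloxy)-3,7-dimethylnon-8-en-1-ol, via B-alkyldisiamylborane 11 (not isolated)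
Conditions: Sia2BH (from BH3·THF and 2-methylbut-2-ene), THF, 0 °C; NaOH, H2O2
Reagents that add atoms: hydrogen peroxide, OO
Why: Hydroboration–oxidation (anti-Markovnikov hydration); disiamylborane is very sensitive to substitution at the allylic carbon, so the vinyl group on the tertiary C10 reacts while the vinyl group on the fully substituted, oxygen-bearing C4 is both more hindered and inductively deactivated.

Step 7
Reactants: 12 (3R,4S,7R)-4-(tert-butyldimethylsilyloxy)-7-(4-methoxybenzyloxy)-3,7-dimethylnon-8-en-1-ol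
Product: 13 (3R,4S,7R)-4-(tert-butyldimethylsilyloxy)-7-(4-methoxybenzyloxy)-3,7-dimethylnon-8-enal
Conditions: Dess–Martin periodinane, NaHCO3, CH2Cl2, 0 °C → rt
Reagents that add atoms: none
Why: Dess–Martin oxidation of a primary alcohol under buffered conditions; the α-carbon C9 is a methylene, so no stereocentre is at risk.

Step 8
Reactants: 14 tetronic acid, furan-2,4(3H,5H)-dione
Product: 15 4-chloro-2-oxo-2,5-dihydrofuran-3-carbaldehyde
Conditions: POCl3, DMF, ClCH2CH2Cl, 0 °C → rt; aq. NaOAc
Reagents that add atoms: N,N-dimethylformamide, CN(C)C=O; POCl3, O=P(Cl)(Cl)Cl; water, O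
Why: Vilsmeier–Haack–Arnold chloroformylation of an enolised cyclic 1,3-dicarbonyl compound: the nucleophilic carbon (C11) is formylated, which installs C13, and the enol hydroxyl on C7 is exchanged for chloride.

Step 9
Reactants: 15 4-chloro-2-oxo-2,5-dihydrofuran-3-carbaldehyde
Product: 16 4-iodo-2-oxo-2,5-dihydrofuran-3-carbaldehyde
Conditions: NaI, acetone, rt, dark
Reagents that add atoms: NaI, [Na+].[I-]
Why: Halide exchange by conjugate addition–elimination at the doubly activated β-carbon (a vinylogous Finkelstein reaction), driven by precipitation of NaCl; the iodide is wanted for fast oxidative addition in step 12.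

Step 10
Reactants: 16 4-iodo-2-oxo-2,5-dihydrofuran-3-carbaldehyde
Product: 17 3-(hydroxymethyl)-4-iodofuran-2(5H)-one
Conditions: NaBH4, CeCl3·7H2O, THF/MeOH, −78 °C
Reagents that add atoms: none
Why: Luche reduction; the cerium-modified borohydride attacks the aldehyde in 1,2-fashion at low temperature faster than hydride adds to the β-iodo enoate.

Step 11
Reactants: 17 3-(hydroxymethyl)-4-iodofuran-2(5H)-one
Product: 18 3-[(tert-butyldimethylsilyloxy)methyl]-4-iodofuran-2(5H)-one
Conditions: TBSOTf, 2,6-lutidine, CH2Cl2, −78 °C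
Reagents that add atoms: tert-butyldimethylsilyl triflate, CC(C)(C)[Si](C)(C)OS(=O)(=O)C(F)(F)F
Why: O-silylation with a silyl triflate and a hindered, non-nucleophilic base, chosen because nucleophilic amines would displace the vinylogous acyl iodide.

Step 12
Reactants: 13 (3R,4S,7R)-4-(tert-butyldimethylsilyloxy)-7-(4-methoxybenzyloxy)-3,7-dimethylnon-8-enal; 18 3-[(tert-butyldimethylsilyloxy)methyl]-4-iodofuran-2(5H)-one
Product: 19 4-[(3R,4S,7R)-4-(tert-butyldimethylsilyloxy)-1-hydroxy-7-(4-methoxybenzyloxy)-3,7-dimethylnon-8-en-1-yl]-3-[(tert-butyldimethylsilyloxy)methyl]furan-2(5H)-one (both epimers at the carbinol C8)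
Conditions: CrCl2, NiCl2 (cat.), DMF/THF, rt
Reagents that add atoms: none
Why: Nozaki–Hiyama–Kishi coupling: zerovalent nickel inserts into the activated C7–I bond, transmetallation gives an alkenyl species of trivalent chromium that adds to the aldehyde and tolerates the lactone, its acidic γ-methylene and the silyl ethers; C8 is formed without control and is corrected in steps 13 and 14.

Step 13
Reactants: 19 4-[(3R,4S,7R)-4-(tert-butyldimethylsilyloxy)-1-hydroxy-7-(4-methoxybenzyloxy)-3,7-dimethylnon-8-en-1-yl]-3-[(tert-butyldimethylsilyloxy)methyl]furan-2(5H)-one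
Product: 20 4-[(3R,4S,7R)-4-(tert-butyldimethylsilyloxy)-7-(4-methoxybenzyloxy)-3,7-dimethylnon-8-enoyl]-3-[(tert-butyldimethylsilyloxy)methyl]furan-2(5H)-one
Conditions: Dess–Martin periodinane, NaHCO3, CH2Cl2, 0 °C
Reagents that add atoms: none
Why: Dess–Martin oxidation of the allylic-type secondary alcohol removes the uncontrolled C8 centre; the acylbutenolide is used at once.

Step 14
Reactants: 20 4-[(3R,4S,7R)-4-(tert-butyldimethylsilyloxy)-7-(4-methoxybenzyloxy)-3,7-dimethylnon-8-enoyl]-3-[(tert-butyldimethylsilyloxy)methyl]furan-2(5H)-one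
Product: 21 4-[(1S,3R,4S,7R)-4-(tert-butyldimethylsilyloxy)-1-hydroxy-7-(4-methoxybenzyloxy)-3,7-dimethylnon-8-en-1-yl]-3-[(tert-butyldimethylsilyloxy)methyl]furan-2(5H)-one
Conditions: (R)-1-methyl-3,3-diphenyltetrahydro-1H,3H-pyrrolo[1,2-c][1,3,2]oxazaborole [(R)-Me-CBS] (0.3 equiv), catecholborane, toluene, −78 °C
Reagents that add atoms: none
Why: Corey–Bakshi–Shibata reduction: with the (R)-oxazaborolidine the hydride goes to the face that gives 8S when the tetrasubstituted butenolide carbon is the large and the C9 methylene the small group; catecholborane is used because it does not hydroborate the remaining vinyl group at this temperature.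

Step 15
Reactants: 21 4-[(1S,3R,4S,7R)-4-(tert-butyldimethylsilyloxy)-1-hydroxy-7-(4-methoxybenzyloxy)-3,7-dimethylnon-8-en-1-yl]-3-[(tert-butyldimethylsilyloxy)methyl]furan-2(5H)-one
Product: 22 4-[(1S,3R,4S,7R)-4-(tert-butyldimethylsilyloxy)-7-(4-methoxybenzyloxy)-3,7-dimethyl-1-(triethylsilyloxy)non-8-en-1-yl]-3-[(tert-butyldimethylsilyloxy)methyl]furan-2(5H)-one
Conditions: TESCl, imidazole, DMF, 0 °C
Reagents that add atoms: chlorotriethylsilane, CC[Si](Cl)(CC)CC
Why: Standard O-silylation; the TES group is chosen so that C8 can later be freed before the two TBS ethers.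

Step 16
Reactants: 22 4-[(1S,3R,4S,7R)-4-(tert-butyldimethylsilyloxy)-7-(4-methoxybenzyloxy)-3,7-dimethyl-1-(triethylsilyloxy)non-8-en-1-yl]-3-[(tert-butyldimethylsilyloxy)methyl]furan-2(5H)-one
Product: 24 4-[(1S,3R,4S,7R)-4-(tert-butyldimethylsilyloxy)-7-(4-methoxybenzyloxy)-3,7-dimethyl-8-oxo-1-(triethylsilyloxy)octyl]-3-[(tert-butyldimethylsilyloxy)methyl]furan-2(5H)-one, via vicinal diol 23 (not isolated)
Conditions: OsO4 (cat.), NaIO4, 2,6-lutidine, 1,4-dioxane/H2O, rt
Reagents that add atoms: OsO4, O=[Os](=O)(=O)=O; NaIO4, [Na+].[O-]I(=O)(=O)=O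
Why: Lemieux–Johnson cleavage: OsO4 dihydroxylates only the monosubstituted vinyl group (the butenolide alkene is tetrasubstituted and electron-poor) and periodate cleaves the diol; the C5 aldehyde has no α-hydrogen, so C4 cannot epimerise.

Step 17
Reactants: 24 4-[(1S,3R,4S,7R)-4-(tert-butyldimethylsilyloxy)-7-(4-methoxybenzyloxy)-3,7-dimethyl-8-oxo-1-(triethylsilyloxy)octyl]-3-[(tert-butyldimethylsilyloxy)methyl]furan-2(5H)-one
Product: 25 3-[(tert-butyldimethylsilyloxy)methyl]-4-[(1S,3R,4S,7R)-4-(tert-butyldimethylsilyloxy)-7-(4-methoxybenzyloxy)-3,7-dimethyl-8-oxo-1-(triethylsilyloxy)octyl]-2-(triisopropylsilyloxy)furan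
Conditions: TIPSOTf, Et3N, CH2Cl2, −78 → 0 °C; filtration through basic alumina
Reagents that add atoms: triisopropylsilyl triflate, CC(C)[Si](OS(=O)(=O)C(F)(F)F)(C(C)C)C(C)C
Why: Soft enolisation of the butenolide: O-silylation of the lactone carbonyl and loss of a C6 proton give the aromatic 2-silyloxyfuran; the aldehyde cannot enolise, and the bulky silyl triflate is consumed by the amine-assisted silylation before it can promote an aldol addition.

Step 18
Reactants: 25 3-[(tert-butyldimethylsilyloxy)methyl]-4-[(1S,3R,4S,7R)-4-(tert-butyldimethylsilyloxy)-7-(4-methoxybenzyloxy)-3,7-dimethyl-8-oxo-1-(triethylsilyloxy)octyl]-2-(triisopropylsilyloxy)furan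
Product: 26 (1S,4R,5R,6S,8S,10R)-1,13-bis(tert-butyldimethylsilyloxy)-5-hydroxy-4-(4-methoxybenzyloxy)-8-(triethylsilyloxy)germacr-7(11)-en-12,6-olide
Conditions: MgBr2·OEt2 (3 equiv), CH2Cl2, 0.001 M, slow addition of 25, −78 → −20 °C; aq. NaHCO3
Reagents that add atoms: none
Why: Proposed new method: MgBr2 binds the aldehyde oxygen and the C4 ether oxygen in a five-membered chelate, the furan attacks C5 through its free α-position C6, and the resulting silyloxy-oxocarbenium ion loses the silyl group to bromide, which restores the butenolide C7=C11; the closest known reaction is the intermolecular vinylogous Mukaiyama aldol addition of 2-silyloxyfurans to chelated α-alkoxy aldehydes. The ten-membered ring closes by C–C bond formation between the chain ends in a 10-(enolendo)-exo-trig mode, helped by the planar furan and the rigid chelate, which leave few freely rotating bonds, and by high dilution. C5 is controlled by the chelate (Cram chelate model): C6 enters on the face of the carbonyl that carries the C15 methyl, anti to the C3 methylene, which is also the face the tether reaches with an extended C3–C4–C5–C6 torsion, and this gives 5R. C6 is controlled by C8: allylic strain holds the C8 hydrogen in the furan plane next to the C13 substituent, C9 leaves one face and C5 bonds to the other, a same-sign gauche arrangement about C6–C7–C8 that corresponds to 6S for 8S. The step needs ring closure over oligomerisation (dilution, slow addition), attack at C6 and not at C11 (C11 is substituted and would give an eight-membered ring), and the 5R,6S pair, which is secured only if chelate and tether can be satisfied in one transition state. The silyl ethers do not compete for magnesium, and the temperature is kept low so that bromide does not cleave the PMB ether.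

Step 19
Reactants: 26 (1S,4R,5R,6S,8S,10R)-1,13-bis(tert-butyldimethylsilyloxy)-5-hydroxy-4-(4-methoxybenzyloxy)-8-(triethylsilyloxy)germacr-7(11)-en-12,6-olide
Product: 27 (1S,4R,5R,6S,8S,10R)-1,13-bis(tert-butyldimethylsilyloxy)-5-(methanesulfonyloxy)-4-(4-methoxybenzyloxy)-8-(triethylsilyloxy)germacr-7(11)-en-12,6-olide
Conditions: MsCl, Et3N, CH2Cl2, −20 → 0 °C
Reagents that add atoms: methanesulfonyl chloride, CS(=O)(=O)Cl
Why: Mesylation through sulfene, which suits the hindered secondary alcohol; the O–S bond is formed, so C5 keeps its configuration, and the short, cold reaction limits elimination toward C6.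

Step 20
Reactants: 27 (1S,4R,5R,6S,8S,10R)-1,13-bis(tert-butyldimethylsilyloxy)-5-(methanesulfonyloxy)-4-(4-methoxybenzyloxy)-8-(triethylsilyloxy)germacr-7(11)-en-12,6-olide
Product: 28 (1S,4R,5R,6S,8S,10R)-1,13-bis(tert-butyldimethylsilyloxy)-4-hydroxy-5-(methanesulfonyloxy)-8-(triethylsilyloxy)germacr-7(11)-en-12,6-olide
Conditions: DDQ, CH2Cl2/pH 7 buffer, 0 °C → rt
Reagents that add atoms: none
Why: Oxidative cleavage of the PMB ether by DDQ, with water hydrolysing the oxocarbenium ion; because the C5 oxygen is already capped as the mesylate, no benzylidene acetal can form.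

Step 21
Reactants: 28 (1S,4R,5R,6S,8S,10R)-1,13-bis(tert-butyldimethylsilyloxy)-4-hydroxy-5-(methanesulfonyloxy)-8-(triethylsilyloxy)germacr-7(11)-en-12,6-olide
Product: 29 (1S,4R,5S,6S,8S,10R)-1,13-bis(tert-butyldimethylsilyloxy)-4,5-epoxy-8-(triethylsilyloxy)germacr-7(11)-en-12,6-olide
Conditions: K2CO3, MeOH, −10 → 0 °C
Reagents that add atoms: none
Why: Intramolecular Williamson reaction (3-exo-tet): the tertiary C4 alkoxide displaces the mesylate from the rear, inverting C5 from R to S while C4 keeps its oxygen and configuration, which gives the cis epoxide with C3 and C6 on the same side.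

Step 22
Reactants: 29 (1S,4R,5S,6S,8S,10R)-1,13-bis(tert-butyldimethylsilyloxy)-4,5-epoxy-8-(triethylsilyloxy)germacr-7(11)-en-12,6-olide
Product: 30 (1S,4R,5S,6S,8S,10R)-1,13-bis(tert-butyldimethylsilyloxy)-4,5-epoxy-8-hydroxygermacr-7(11)-en-12,6-olide
Conditions: HF·pyridine, pyridine, THF, 0 °C
Reagents that add atoms: none
Why: Selective desilylation: a secondary TES ether is cleaved by buffered HF·pyridine much faster than either TBS ether, and the excess pyridine keeps the medium too weakly acidic to open the epoxide.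

Step 23
Reactants: 30 (1S,4R,5S,6S,8S,10R)-1,13-bis(tert-butyldimethylsilyloxy)-4,5-epoxy-8-hydroxygermacr-7(11)-en-12,6-olide
Product: 31 (1S,4R,5S,6S,8S,10R)-1,13-bis(tert-butyldimethylsilyloxy)-4,5-epoxy-8-(methacryloyloxy)germacr-7(11)-en-12,6-olide
Conditions: methacrylic anhydride, Et3N, 4-(dimethylamino)pyridine (cat.), CH2Cl2, 0 °C
Reagents that add atoms: methacrylic anhydride, C=C(C)C(=O)OC(=O)C(C)=C
Why: Acyl transfer catalysed by 4-(dimethylamino)pyridine onto the only free hydroxyl; the O–acyl bond is formed, so C8 is unchanged, and the mild base at 0 °C spares the C6 hydrogen.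

Step 24
Reactants: 31 (1S,4R,5S,6S,8S,10R)-1,13-bis(tert-butyldimethylsilyloxy)-4,5-epoxy-8-(methacryloyloxy)germacr-7(11)-en-12,6-olide
Product: 32 (1S,4R,5S,6S,8S,10R)-4,5-epoxy-1,13-dihydroxy-8-(methacryloyloxy)germacr-7(11)-en-12,6-olide
Conditions: HF·pyridine, pyridine, THF, 0 °C → rt
Reagents that add atoms: none
Why: Fluoride-mediated cleavage of both TBS ethers under buffered, non-basic conditions that leave the two esters, the epoxide and the C6 hydrogen alone.

Step 25
Reactants: 32 (1S,4R,5S,6S,8S,10R)-4,5-epoxy-1,13-dihydroxy-8-(methacryloyloxy)germacr-7(11)-en-12,6-olide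
Product: 33 (1S,4R,5S,6S,8S,10R)-13-acetoxy-4,5-epoxy-1-hydroxy-8-(methacryloyloxy)germacr-7(11)-en-12,6-olide (CNP0119405.1)
Conditions: AcCl (1.05 equiv), 2,4,6-collidine, CH2Cl2, −78 °C
Reagents that add atoms: acetyl chloride, CC(=O)Cl
Why: Selective acylation of a primary alcohol with an acyl chloride and a hindered pyridine base at low temperature; the secondary C1 hydroxyl, flanked by the methyl-bearing C10 in the ring, reacts much more slowly.

## Compound list

1 | (R)-linalool, (3R)-3,7-dimethylocta-1,6-dien-3-ol | CC(C)=CCC[C@](C)(C=C)O | starting material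
2 | (3R)-3-(4-methoxybenzyloxy)-3,7-dimethylocta-1,6-diene | CC(C)=CCC[C@](C)(C=C)OCc1ccc(OC)cc1 | intermediate
3 | 2-[(3R)-3-(4-methoxybenzyloxy)-3-methylpent-4-en-1-yl]-3,3-dimethyloxirane (epimers at the oxirane CH) | CC1(C)OC1CC[C@](C)(C=C)OCc1ccc(OC)cc1 | intermediate
4 | (4R)-4-(4-methoxybenzyloxy)-4-methylhex-5-enal | O=CCC[C@](C)(C=C)OCc1ccc(OC)cc1 | intermediate
5 | trans-but-2-ene | C/C=C/C | starting material
6 | (E)-but-2-enylpotassium | C/C=C/C[K] | intermediate
7 | (E)-but-2-enylbis(isopinocampheyl)borane, Ipc from (−)-α-pinene | C/C=C/CB([C@H]1C[C@H]2C[C@@H]([C@@H]1C)C2(C)C)[C@H]1C[C@H]2C[C@@H]([C@@H]1C)C2(C)C | intermediate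
8 | bis(isopinocampheyl)borinate of alcohol 9 | C=C[C@@H](C)[C@@H](OB([C@H]1C[C@H]2C[C@@H]([C@@H]1C)C2(C)C)[C@H]1C[C@H]2C[C@@H]([C@@H]1C)C2(C)C)CC[C@](C)(C=C)OCc1ccc(OC)cc1 | intermediate
9 | (3R,4S,7R)-7-(4-methoxybenzyloxy)-3,7-dimethylnona-1,8-dien-4-ol | C=C[C@@H](C)[C@@H](O)CC[C@](C)(C=C)OCc1ccc(OC)cc1 | intermediate
10 | (3R,4S,7R)-4-(tert-butyldimethylsilyloxy)-7-(4-methoxybenzyloxy)-3,7-dimethylnona-1,8-diene | C=C[C@@H](C)[C@@H](O[Si](C)(C)C(C)(C)C)CC[C@](C)(C=C)OCc1ccc(OC)cc1 | intermediate
11 | bis(3-methylbutan-2-yl)[(3R,4S,7R)-4-(tert-butyldimethylsilyloxy)-7-(4-methoxybenzyloxy)-3,7-dimethylnon-8-en-1-yl]borane | CC(C)C(C)B(CC[C@@H](C)[C@@H](O[Si](C)(C)C(C)(C)C)CC[C@](C)(C=C)OCc1ccc(OC)cc1)C(C)C(C)C | intermediate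
12 | (3R,4S,7R)-4-(tert-butyldimethylsilyloxy)-7-(4-methoxybenzyloxy)-3,7-dimethylnon-8-en-1-ol | OCC[C@@H](C)[C@@H](O[Si](C)(C)C(C)(C)C)CC[C@](C)(C=C)OCc1ccc(OC)cc1 | intermediate
13 | (3R,4S,7R)-4-(tert-butyldimethylsilyloxy)-7-(4-methoxybenzyloxy)-3,7-dimethylnon-8-enal | O=CC[C@@H](C)[C@@H](O[Si](C)(C)C(C)(C)C)CC[C@](C)(C=C)OCc1ccc(OC)cc1 | intermediate
14 | tetronic acid, furan-2,4(3H,5H)-dione | O=C1CC(=O)CO1 | starting material
15 | 4-chloro-2-oxo-2,5-dihydrofuran-3-carbaldehyde | O=CC1=C(Cl)COC1=O | intermediate
16 | 4-iodo-2-oxo-2,5-dihydrofuran-3-carbaldehyde | O=CC1=C(I)COC1=O | intermediate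
17 | 3-(hydroxymethyl)-4-iodofuran-2(5H)-one | OCC1=C(I)COC1=O | intermediate
18 | 3-[(tert-butyldimethylsilyloxy)methyl]-4-iodofuran-2(5H)-one | CC(C)(C)[Si](C)(C)OCC1=C(I)COC1=O | intermediate
19 | 4-[(3R,4S,7R)-4-(tert-butyldimethylsilyloxy)-1-hydroxy-7-(4-methoxybenzyloxy)-3,7-dimethylnon-8-en-1-yl]-3-[(tert-butyldimethylsilyloxy)methyl]furan-2(5H)-one (epimers at C8) | CC(C)(C)[Si](C)(C)OCC1=C(COC1=O)C(O)C[C@@H](C)[C@@H](O[Si](C)(C)C(C)(C)C)CC[C@](C)(C=C)OCc1ccc(OC)cc1 | intermediate
20 | 4-[(3R,4S,7R)-4-(tert-butyldimethylsilyloxy)-7-(4-methoxybenzyloxy)-3,7-dimethylnon-8-enoyl]-3-[(tert-butyldimethylsilyloxy)methyl]furan-2(5H)-one | CC(C)(C)[Si](C)(C)OCC1=C(COC1=O)C(=O)C[C@@H](C)[C@@H](O[Si](C)(C)C(C)(C)C)CC[C@](C)(C=C)OCc1ccc(OC)cc1 | intermediate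
21 | 4-[(1S,3R,4S,7R)-4-(tert-butyldimethylsilyloxy)-1-hydroxy-7-(4-methoxybenzyloxy)-3,7-dimethylnon-8-en-1-yl]-3-[(tert-butyldimethylsilyloxy)methyl]furan-2(5H)-one | CC(C)(C)[Si](C)(C)OCC1=C(COC1=O)[C@@H](O)C[C@@H](C)[C@@H](O[Si](C)(C)C(C)(C)C)CC[C@](C)(C=C)OCc1ccc(OC)cc1 | intermediate
22 | 4-[(1S,3R,4S,7R)-4-(tert-butyldimethylsilyloxy)-7-(4-methoxybenzyloxy)-3,7-dimethyl-1-(triethylsilyloxy)non-8-en-1-yl]-3-[(tert-butyldimethylsilyloxy)methyl]furan-2(5H)-one | CC(C)(C)[Si](C)(C)OCC1=C(COC1=O)[C@@H](O[Si](CC)(CC)CC)C[C@@H](C)[C@@H](O[Si](C)(C)C(C)(C)C)CC[C@](C)(C=C)OCc1ccc(OC)cc1 | intermediate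
23 | 8,9-diol of 22 (nonyl chain numbering; epimers at the new carbinol carbon, which is C5) | CC(C)(C)[Si](C)(C)OCC1=C(COC1=O)[C@@H](O[Si](CC)(CC)CC)C[C@@H](C)[C@@H](O[Si](C)(C)C(C)(C)C)CC[C@](C)(C(O)CO)OCc1ccc(OC)cc1 | intermediate
24 | 4-[(1S,3R,4S,7R)-4-(tert-butyldimethylsilyloxy)-7-(4-methoxybenzyloxy)-3,7-dimethyl-8-oxo-1-(triethylsilyloxy)octyl]-3-[(tert-butyldimethylsilyloxy)methyl]furan-2(5H)-one | CC(C)(C)[Si](C)(C)OCC1=C(COC1=O)[C@@H](O[Si](CC)(CC)CC)C[C@@H](C)[C@@H](O[Si](C)(C)C(C)(C)C)CC[C@](C)(C=O)OCc1ccc(OC)cc1 | intermediate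
25 | 3-[(tert-butyldimethylsilyloxy)methyl]-4-[(1S,3R,4S,7R)-4-(tert-butyldimethylsilyloxy)-7-(4-methoxybenzyloxy)-3,7-dimethyl-8-oxo-1-(triethylsilyloxy)octyl]-2-(triisopropylsilyloxy)furan | CC(C)[Si](C(C)C)(C(C)C)Oc1occ([C@@H](O[Si](CC)(CC)CC)C[C@@H](C)[C@@H](O[Si](C)(C)C(C)(C)C)CC[C@@](C)(OCc2ccc(OC)cc2)C=O)c1CO[Si](C)(C)C(C)(C)C | intermediate
26 | (1S,4R,5R,6S,8S,10R)-1,13-bis(tert-butyldimethylsilyloxy)-5-hydroxy-4-(4-methoxybenzyloxy)-8-(triethylsilyloxy)germacr-7(11)-en-12,6-olide | CC[Si](CC)(CC)O[C@H]1C[C@@H](C)[C@@H](O[Si](C)(C)C(C)(C)C)CC[C@@](C)(OCc2ccc(OC)cc2)[C@H](O)[C@H]2OC(=O)C(CO[Si](C)(C)C(C)(C)C)=C12 | intermediate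
27 | (1S,4R,5R,6S,8S,10R)-1,13-bis(tert-butyldimethylsilyloxy)-5-(methanesulfonyloxy)-4-(4-methoxybenzyloxy)-8-(triethylsilyloxy)germacr-7(11)-en-12,6-olide | CC[Si](CC)(CC)O[C@H]1C[C@@H](C)[C@@H](O[Si](C)(C)C(C)(C)C)CC[C@@](C)(OCc2ccc(OC)cc2)[C@H](OS(C)(=O)=O)[C@H]2OC(=O)C(CO[Si](C)(C)C(C)(C)C)=C12 | intermediate
28 | (1S,4R,5R,6S,8S,10R)-1,13-bis(tert-butyldimethylsilyloxy)-4-hydroxy-5-(methanesulfonyloxy)-8-(triethylsilyloxy)germacr-7(11)-en-12,6-olide | CC[Si](CC)(CC)O[C@H]1C[C@@H](C)[C@@H](O[Si](C)(C)C(C)(C)C)CC[C@@](C)(O)[C@H](OS(C)(=O)=O)[C@H]2OC(=O)C(CO[Si](C)(C)C(C)(C)C)=C12 | intermediate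
29 | (1S,4R,5S,6S,8S,10R)-1,13-bis(tert-butyldimethylsilyloxy)-4,5-epoxy-8-(triethylsilyloxy)germacr-7(11)-en-12,6-olide | CC[Si](CC)(CC)O[C@H]1C[C@@H](C)[C@@H](O[Si](C)(C)C(C)(C)C)CC[C@@]2(C)O[C@H]2[C@H]2OC(=O)C(CO[Si](C)(C)C(C)(C)C)=C12 | intermediate
30 | (1S,4R,5S,6S,8S,10R)-1,13-bis(tert-butyldimethylsilyloxy)-4,5-epoxy-8-hydroxygermacr-7(11)-en-12,6-olide | O[C@H]1C[C@@H](C)[C@@H](O[Si](C)(C)C(C)(C)C)CC[C@@]2(C)O[C@H]2[C@H]2OC(=O)C(CO[Si](C)(C)C(C)(C)C)=C12 | intermediate
31 | (1S,4R,5S,6S,8S,10R)-1,13-bis(tert-butyldimethylsilyloxy)-4,5-epoxy-8-(methacryloyloxy)germacr-7(11)-en-12,6-olide | C=C(C)C(=O)O[C@H]1C[C@@H](C)[C@@H](O[Si](C)(C)C(C)(C)C)CC[C@@]2(C)O[C@H]2[C@H]2OC(=O)C(CO[Si](C)(C)C(C)(C)C)=C12 | intermediate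
32 | (1S,4R,5S,6S,8S,10R)-4,5-epoxy-1,13-dihydroxy-8-(methacryloyloxy)germacr-7(11)-en-12,6-olide | C=C(C)C(=O)O[C@H]1C[C@@H](C)[C@@H](O)CC[C@@]2(C)O[C@H]2[C@H]2OC(=O)C(CO)=C12 | intermediate
33 | (1S,4R,5S,6S,8S,10R)-13-acetoxy-4,5-epoxy-1-hydroxy-8-(methacryloyloxy)germacr-7(11)-en-12,6-olide, CNP0119405.1 | C=C(C)C(=O)O[C@H]1C[C@@H](C)[C@@H](O)CC[C@@]2(C)O[C@H]2[C@H]2OC(=O)C(COC(C)=O)=C12 | target

## Step count

Total step count: 25. Longest linear sequence: 21 steps (steps 1–7 and 12–25, from 1 to 33); the branch from 14 to 18 has 4 steps (steps 8–11).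

## Least certain steps and fallbacks

**Step 18 (key step, proposed new method).** Most likely failure: intermolecular aldol addition and oligomerisation overtake closure of the strained ten-membered ring, or the ring closes through the other furan face (wrong C6) because the chelate geometry and the tether cannot be satisfied together. Protodesilylation back to 24, or loss of the PMB group to the Lewis acid, would also stop the reaction. Fallback with known chemistry: make C5–C6 intermolecularly and close the ring at C7–C8. It sets out from alcohol 12 and iodide 18 and returns at mesylate 27.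
- Alcohol 12 would be silylated (TESCl, imidazole) to the primary triethylsilyl ether F1.
- The vinyl group of F1 is cleaved (OsO4 cat., NaIO4, 2,6-lutidine) to the α-alkoxy aldehyde F2.
- Iodide 18 is converted (TIPSOTf, Et3N) into the 4-iodo-2-silyloxyfuran F3.
- F2 and F3 are combined with MgBr2·OEt2 in CH2Cl2 at −78 °C, an intermolecular chelation-controlled vinylogous Mukaiyama aldol addition, to give the adduct F4.
- Mesylation gives the mesylate F5.
- Swern oxidation, which converts primary triethylsilyl ethers directly into aldehydes, gives the iodo aldehyde F6.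
- An intramolecular Nozaki–Hiyama–Kishi reaction (CrCl2, NiCl2 cat., DMF, high dilution) closes the ring to the macrocyclic carbinol F7 as C8 epimers.
- Dess–Martin oxidation gives the macrocyclic ketone F8.
- Reduction with the (R)-oxazaborolidine and catecholborane gives the 8S alcohol F9, and TESCl/imidazole returns to 27.

**Step 17.** Most likely failure: the silyl triflate triggers an unchelated aldol addition of the dienol ether as it forms, or the dienol ether hydrolyses during isolation. Fallback: do not isolate it. Aldehyde 24 is first chelated with MgBr2·OEt2 at high dilution, and Et3N and TIPSOTf are then added slowly at −78 °C, so that 25 is formed in the presence of the chelate and consumed directly to 26. The fallback sets out from 24 and returns at 26.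

**Step 21.** Most likely failure: base removes the C6 hydrogen and the mesylate is lost by elimination through the butenolide dienolate, or C6 epimerises, in competition with the epoxide closure. Fallback without base or mesylate: from 26 the PMB group is removed with MgBr2·OEt2 and Me2S to give the 4,5-diol F10. Mitsunobu cyclodehydration (PPh3, diisopropyl azodicarboxylate, toluene) then activates the secondary C5 hydroxyl and lets the tertiary C4 oxygen displace it with inversion, returning at 29.

**Step 6.** Most likely failure: the borane also adds to the C4 vinyl group, so that chemoselectivity between the two terminal alkenes is incomplete. Fallback on a different principle of discrimination: cross-metathesis of 10 with vinylboronic acid pinacol ester (second-generation Grubbs catalyst) to the (E)-alkenylboronate F11. The vinyl group on the fully substituted ether carbon is a poor metathesis partner. Oxidation with NaBO3·4H2O then gives aldehyde 13 directly.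

**Step 14.** Most likely failure: poor facial selectivity, if the catalyst does not distinguish the butenolide carbon from the β-branched chain well enough, or conjugate reduction of the ene-dicarbonyl system. Fallback without the ketone: the C8 epimers of 19 are separated. The 8S epimer is 21. The 8R epimer is inverted by a Mitsunobu reaction with 4-nitrobenzoic acid (PPh3, diisopropyl azodicarboxylate) to the 8S ester F12, and methanolysis (K2CO3, MeOH) returns to 21.

## Further compounds

F1 | step 18 | (3R,4S,7R)-4-(tert-butyldimethylsilyloxy)-7-(4-methoxybenzyloxy)-3,7-dimethyl-1-(triethylsilyloxy)non-8-ene | CC[Si](CC)(CC)OCC[C@@H](C)[C@@H](O[Si](C)(C)C(C)(C)C)CC[C@](C)(C=C)OCc1ccc(OC)cc1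
F2 | step 18 | (2R,5S,6R)-5-(tert-butyldimethylsilyloxy)-2-(4-methoxybenzyloxy)-2,6-dimethyl-8-(triethylsilyloxy)octanal | CC[Si](CC)(CC)OCC[C@@H](C)[C@@H](O[Si](C)(C)C(C)(C)C)CC[C@](C)(C=O)OCc1ccc(OC)cc1
F3 | step 18 | 3-[(tert-butyldimethylsilyloxy)methyl]-4-iodo-2-(triisopropylsilyloxy)furan | CC(C)[Si](C(C)C)(C(C)C)Oc1occ(I)c1CO[Si](C)(C)C(C)(C)C
F4 | step 18 | open-chain aldol adduct: 5-substituted 3-[(tert-butyldimethylsilyloxy)methyl]-4-iodofuran-2(5H)-one with C5-OH, C4-OPMB, C1-OTBS and C8-OTES (primary), C4, C5 and C6 arranged as in 26 | CC[Si](CC)(CC)OCC[C@@H](C)[C@@H](O[Si](C)(C)C(C)(C)C)CC[C@@](C)(OCc1ccc(OC)cc1)[C@H](O)[C@H]1OC(=O)C(CO[Si](C)(C)C(C)(C)C)=C1I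
F5 | step 18 | C5 methanesulfonate of F4 | CC[Si](CC)(CC)OCC[C@@H](C)[C@@H](O[Si](C)(C)C(C)(C)C)CC[C@@](C)(OCc1ccc(OC)cc1)[C@H](OS(C)(=O)=O)[C@H]1OC(=O)C(CO[Si](C)(C)C(C)(C)C)=C1I
F6 | step 18 | C8 aldehyde from F5 (iodobutenolide mesylate with free aldehyde at the chain end) | O=CC[C@@H](C)[C@@H](O[Si](C)(C)C(C)(C)C)CC[C@@](C)(OCc1ccc(OC)cc1)[C@H](OS(C)(=O)=O)[C@H]1OC(=O)C(CO[Si](C)(C)C(C)(C)C)=C1I
F7 | step 18 | (1S,4R,5R,6S,10R)-1,13-bis(tert-butyldimethylsilyloxy)-8-hydroxy-5-(methanesulfonyloxy)-4-(4-methoxybenzyloxy)germacr-7(11)-en-12,6-olide (epimers at C8) | OC1C[C@@H](C)[C@@H](O[Si](C)(C)C(C)(C)C)CC[C@@](C)(OCc2ccc(OC)cc2)[C@H](OS(C)(=O)=O)[C@H]2OC(=O)C(CO[Si](C)(C)C(C)(C)C)=C12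
F8 | step 18 | (1S,4R,5R,6S,10R)-1,13-bis(tert-butyldimethylsilyloxy)-5-(methanesulfonyloxy)-4-(4-methoxybenzyloxy)-8-oxogermacr-7(11)-en-12,6-olide | O=C1C[C@@H](C)[C@@H](O[Si](C)(C)C(C)(C)C)CC[C@@](C)(OCc2ccc(OC)cc2)[C@H](OS(C)(=O)=O)[C@H]2OC(=O)C(CO[Si](C)(C)C(C)(C)C)=C12
F9 | step 18 | (1S,4R,5R,6S,8S,10R)-1,13-bis(tert-butyldimethylsilyloxy)-8-hydroxy-5-(methanesulfonyloxy)-4-(4-methoxybenzyloxy)germacr-7(11)-en-12,6-olide | O[C@H]1C[C@@H](C)[C@@H](O[Si](C)(C)C(C)(C)C)CC[C@@](C)(OCc2ccc(OC)cc2)[C@H](OS(C)(=O)=O)[C@H]2OC(=O)C(CO[Si](C)(C)C(C)(C)C)=C12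
F0 | step 17 | none | none
F10 | step 21 | (1S,4R,5R,6S,8S,10R)-1,13-bis(tert-butyldimethylsilyloxy)-4,5-dihydroxy-8-(triethylsilyloxy)germacr-7(11)-en-12,6-olide | CC[Si](CC)(CC)O[C@H]1C[C@@H](C)[C@@H](O[Si](C)(C)C(C)(C)C)CC[C@@](C)(O)[C@H](O)[C@H]2OC(=O)C(CO[Si](C)(C)C(C)(C)C)=C12
F11 | step 6 | 2-[(1E,3R,4S,7R)-4-(tert-butyldimethylsilyloxy)-7-(4-methoxybenzyloxy)-3,7-dimethylnona-1,8-dien-1-yl]-4,4,5,5-tetramethyl-1,3,2-dioxaborolane | CC1(C)OB(/C=C/[C@@H](C)[C@@H](O[Si](C)(C)C(C)(C)C)CC[C@](C)(C=C)OCc2ccc(OC)cc2)OC1(C)C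
F12 | step 14 | 4-nitrobenzoate of 21 (8S ester formed from the 8R epimer of 19) | CC(C)(C)[Si](C)(C)OCC1=C(COC1=O)[C@@H](OC(=O)c1ccc(cc1)[N+](=O)[O-])C[C@@H](C)[C@@H](O[Si](C)(C)C(C)(C)C)CC[C@](C)(C=C)OCc1ccc(OC)cc1
A1 | alternative 1 | cis-anti-cis tricyclo[4.4.0.0(2,5)]decanone photoadduct with ring-fusion methyl ester, angular methyl and a silyloxy group on the six-membered ring | COC(=O)[C@@]12CC[C@@H]1[C@@]1(C)C[C@H](O[Si](C)(C)C(C)(C)C)CC(=O)[C@H]12
A2 | alternative 2 | (8S)-8-(4-methoxybenzyloxy)germacra-1(10)E,4Z-dien-6-one | COc1ccc(CO[C@H]2C/C(C)=C/CC/C(C)=C\C(=O)C2)cc1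
A3 | alternative 3 | (1S,4R,5S,6S,8S,10R)-13-acetoxy-1-(tert-butyldimethylsilyloxy)-4,5-epoxy-8-(4-methoxybenzyloxy)germacr-7(11)-en-12,6-olide | COc1ccc(CO[C@H]2C[C@@H](C)[C@@H](O[Si](C)(C)C(C)(C)C)CC[C@@]3(C)O[C@H]3[C@H]3OC(=O)C(COC(C)=O)=C23)cc1
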